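**Late readings.** Late in two runs with the same 4.3 µM of enzyme, at 12.0 h, amber with 87 mM of starting material reads 56.6%, less than the 98.7% of teal with 9 mM, so clock time does not carry from one flask to the next.

| flask | starting material | enzyme | remark | time |
|---|---|---|---|---|
| teal | 9 mM | 4.3 µM | run made earlier |  |
| amber | 87 mM | 4.3 µM | run made earlier |  |
| blue | 43 mM | 2.6 µM | run made earlier |  |
| eta | 120 mM | 6.0 µM |  | 12 h |
| beta | 80 mM | 2.0 µM |  | 12 h |
| epsilon | 10 mM | 1.0 µM |  | 12 h |
| alpha | 20 mM | 8.0 µM |  | 12 h |
| theta | 43 mM | 4.3 µM |  | 12 h |

- teal (time / h: product / %): 1.50: 57.5; 4.00: 82.6; 8.00: 93.5; 12.0: 98.7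
- amber (time / h: product / %): 1.50: 21.6; 4.00: 36.6; 8.00: 48.9; 12.0: 56.6
- blue (time / h: product / %): 3.00: 34.7; 6.00: 48.4; 10.0: 59.3; 12.0: 62.2

(scatter of a reading: 0.5 percentage points)

- what was read earlier has a scatter of 0.5 percentage points, one standard deviation

* all flasks from highest to lowest amount of product, in percent of the starting material charged, at 12 h (eta / beta / epsilon / alpha / theta)
* the same order at 2.0 d (eta / beta / epsilon / alpha / theta)
* the amount of product, in percent of the starting material charged of the flask you put first, at 12 h
* the amount of product, in percent of the starting material charged of the flask you put last, at 12 h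

**The dose.** A better axis is the dose, for alpha at 12 h 17.3 s: enzyme concentration times time, per starting material charged. It counts seconds of enzyme work per molecule of starting material, the usual catalyst loading multiplied by time. Amber at 8.00 h and blue at 6.00 h stand at 1.42 s and 1.31 s and read 48.9% and 48.4%, though amber holds twice the charge.

**The bracket.** If product rises with dose, teal brackets alpha: 13.8 s gave 93.5% and 20.6 s gave 98.7%. Beta, at 1.08 s, lies between amber at 4.00 h, with 0.712 s and 36.6%, and blue at 6.00 h, with 48.4%. My interpolation on the logarithm of dose tightens these to 96.4% for alpha and 44.7% for beta. Alpha has the highest dose and beta the lowest, while theta and epsilon tie at 4.32 s.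

**The forecast.** It gives alpha > theta > epsilon > eta > beta at 12 h and alpha > theta > epsilon > eta > beta at 2.0 d, “slightly favouring theta”. Its top is 96% (94% to 98.5%) and its low 43% (40% to 46%). Both central values lie inside my brackets, each a little under my interpolation .

**The result.** The flasks give alpha > theta > epsilon > eta > beta at 12 h, with alpha at 97.2% and beta at 42.9%, both inside the brackets; at 2.0 d they give alpha > epsilon > theta > eta > beta.

    starting material + enzyme → product + enzyme, rate k1*[starting material]*[enzyme]/(1 + ([starting material]/Km1) + ([product]/Kp1)) (22.0 mM, 2.00 mM, k = 100 L mol⁻¹ s⁻¹)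
    enzyme + product → spent catalyst (k = 4.20 × 10⁻⁴ L mol⁻¹ s⁻¹)

**Equal dose.** Theta and epsilon at 2.0 d match the dose of alpha at 12 h, 17.3 s , yet theta reads 89.0% and epsilon 95.4%, against 97.2% for alpha. At 12.0 h, spent catalyst stood at 34.5% of the enzyme charged in theta and 8.41% in epsilon.

**Second flask.** A neighbour of alpha, charged with 34 mM of starting material, has a dose of 10.2 s. That lies between teal at 4.00 h and 8.00 h, and the same interpolation gives 88.7%. The neighbour gives 90.7%.

Readings and results are simulated for an exercise; noise was put on by code.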